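Remark: C3 of the chroman is R by the CIP rules (C2 > aryl > C4 > H). Chroman numbering (O1 to C8a) is used for rings A and C, chromene numbering for the pyran-fused ring B. Compounds 1, 9, 18 and 21 are catalogue chemicals.

**Retrosynthetic overview**
1. Target 34 is a (3R)-isoflavan. Ring C is opened at O1–C2 (Mitsunobu etherification of 33), and C3–C4 with the C3 stereocentre comes from an Evans alkylation of the ring B arylacetyl imide 20 with the ring A benzylic bromide 29.
2. The dimethylpyran ring on ring B is disconnected at its aryl–O bond and its C4a–C4 bond. Aryne 10 (triple bond across C4a–C8a of the chromene) and 3-methylbut-2-enal 9 give benzoxete 11 by C4a–C4 bond formation, and 11 opens and recloses to chromene 13.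
3. Enabling feature: in ring B the pyran O1 and C4 sit on neighbouring carbons (C8a, C4a), and C4a is flanked by the oxygen-bearing C5. This C5–O bond polarizes the aryne so that oxygen goes to C8a and carbon to C4a, and the O1–CMe2–CH=CH unit is the skeleton of 9.
4. Ring A comes from mirror-symmetric 5-methoxyresorcinol 21. Two directed lithiations place the masked C8 formyl group between the two oxygens and the C4 carbon next to the methoxy group, with no regiochemical choice left open.
5. Ring order: ring B (bought), pyran ring (step 5), ring A (bought), chroman ring C (step 18).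

Key step: step 5

**Route**

Step 1
Reactants: 1 2-bromobenzene-1,3-diol
Product: 3 3-bromo-2,4-dihydroxybenzaldehyde, via aryl iminium chloride 2 (not isolated)
Conditions: POCl3, DMF, MeCN, −15 °C to rt; then H2O, 50 °C
Reagents that add atoms: N,N-dimethylformamide CN(C)C=O (formyl carbon); water O (carbonyl oxygen)
Why: Vilsmeier–Haack formylation goes para to one hydroxyl and ortho to the other; C4 and C6 of 1 are equivalent by symmetry and C2 is blocked by bromine, so only one aldehyde can form.

Step 2
Reactants: 3 3-bromo-2,4-dihydroxybenzaldehyde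
Product: 4 3-bromo-2-hydroxy-4-(methoxymethoxy)benzaldehyde
Conditions: MOMCl (1.05 equiv), K2CO3, acetone, 0 °C to rt
Reagents that add atoms: chloromethyl methyl ether COCCl
Why: Williamson O-alkylation; the 2-hydroxyl is held in a hydrogen bond to the aldehyde, so the free and more acidic 4-hydroxyl should be alkylated selectively.

Step 3
Reactants: 4 3-bromo-2-hydroxy-4-(methoxymethoxy)benzaldehyde
Product: 5 2-bromo-6-ethenyl-3-(methoxymethoxy)phenol
Conditions: MePPh3Br, KOtBu (3 equiv each), THF, 0 °C to rt
Reagents that add atoms: methyltriphenylphosphonium bromide C[P+](c1ccccc1)(c1ccccc1)c1ccccc1.[Br-]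
Why: Wittig methylenation; the excess unstabilized ylide also deprotonates the phenol and still adds to the phenoxide aldehyde.

Step 4
Reactants: 5 2-bromo-6-ethenyl-3-(methoxymethoxy)phenol
Product: 8 6-ethenyl-3-(methoxymethoxy)-2-(trimethylsilyl)phenyl trifluoromethanesulfonate, via aryl trimethylsilyl ether 6 (not isolated), via lithium silylphenolate 7 (not isolated)
Conditions: HN(SiMe3)2, THF, 65 °C, then evaporation; n-BuLi, THF, −100 to −78 °C; Tf2O, −78 °C
Reagents that add atoms: hexamethyldisilazane C[Si](C)(C)N[Si](C)(C)C; triflic anhydride O=S(=O)(OS(=O)(=O)C(F)(F)F)C(F)(F)F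
Why: O-silylation, bromine–lithium exchange, retro-Brook 1,3-shift of silicon from oxygen to carbon and O-triflation of the phenoxide is the standard one-pot route from ortho-bromophenols to ortho-silylaryl triflates (Kobayashi aryne precursors); the exchange at −100 °C should outrun attack on the styrene.

Step 5
Reactants: 8 6-ethenyl-3-(methoxymethoxy)-2-(trimethylsilyl)phenyl trifluoromethanesulfonate; 9 3-methylbut-2-enal
Product: 13 8-ethenyl-5-(methoxymethoxy)-2,2-dimethyl-2H-chromene, via aryne 10 (not isolated), via benzoxete 11 (not isolated), via ortho-quinone methide 12 (not isolated)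
Conditions: CsF (3 equiv), 9 (5 equiv), MeCN, rt, slow addition of 8
Reagents that add atoms: none
Why: Fluoride attacks silicon of 8, triflate leaves and aryne 10 forms with its triple bond between the carbons that become C8a and C4a; the carbonyl oxygen of 9 adds to the aryne carbon remote from the OCH2OCH3-bearing carbon, because the C–O sigma acceptor next to the other aryne carbon makes that carbon the better site for the developing aryl anion (aryne distortion model), and this anion then collapses onto the oxocarbenium carbon, so the C4a–C4 bond is made in the closure of the four-membered ring of benzoxete 11 (stepwise formal (2+2) cycloaddition of the aryne with C=O, 4-endo-trig anion–cation collapse). Ring strain drives the thermal conrotatory 4π opening of 11 to ortho-quinone methide 12, and 12 closes the pyran ring by a disrotatory oxa-6π electrocyclization between the carbonyl oxygen and the dimethyl-substituted terminus, which restores aromaticity. The closest known reaction type is the fluoride-induced reaction of ortho-silylaryl triflates with α,β-unsaturated aldehydes to give 2H-chromenes, related to the trapping of arynes by formamides through benzoxetes. No stereocentre survives: the sp3 carbon of 11 is lost on ring opening and C2 of the chromene carries two methyl groups. The step needs regioselectivity (oxygen on the carbon next to the vinyl group, carbon on the carbon next to the oxygen substituent), which the inductive effect of the OCH2OCH3 group should secure against the weak steric bias of the vinyl group. It also needs chemoselectivity for C=O addition over ene reaction and (4+2) addition, which the excess of 9, the slow generation of 10 and the β,β-disubstitution of 9 should secure.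

Step 6
Reactants: 13 8-ethenyl-5-(methoxymethoxy)-2,2-dimethyl-2H-chromene
Product: 15 2-[5-(methoxymethoxy)-2,2-dimethyl-2H-chromen-8-yl]ethan-1-ol, via B-alkyl-9-BBN 14 (not isolated)
Conditions: 9-BBN, THF, 0 °C to rt; then NaOH, H2O2, 0 °C
Reagents that add atoms: hydrogen peroxide OO
Why: Hydroboration–oxidation; 9-BBN adds anti-Markovnikov to the terminal vinyl group and should leave the cis-disubstituted chromene alkene next to the quaternary carbon untouched.

Step 7
Reactants: 15 2-[5-(methoxymethoxy)-2,2-dimethyl-2H-chromen-8-yl]ethan-1-ol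
Product: 17 [5-(methoxymethoxy)-2,2-dimethyl-2H-chromen-8-yl]acetic acid, via arylacetaldehyde 16 (not isolated)
Conditions: TEMPO (cat.), PhI(OAc)2 (2.2 equiv), MeCN/H2O, rt
Reagents that add atoms: water O
Why: Oxoammonium (TEMPO) oxidation of the primary alcohol through the aldehyde hydrate to the acid under near-neutral conditions that the MOM ether and the chromene should tolerate.

Step 8
Reactants: 17 [5-(methoxymethoxy)-2,2-dimethyl-2H-chromen-8-yl]acetic acid; 18 (4R)-4-benzyl-1,3-oxazolidin-2-one
Product: 20 (4R)-4-benzyl-3-{[5-(methoxymethoxy)-2,2-dimethyl-2H-chromen-8-yl]acetyl}-1,3-oxazolidin-2-one, via mixed pivalic anhydride 19 (not isolated)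
Conditions: PivCl, Et3N, THF, −20 °C; then LiCl, 18, rt
Reagents that add atoms: none
Why: N-acylation of the Evans oxazolidinone through the mixed pivalic anhydride; LiCl makes the oxazolidinone acidic enough for Et3N.

Step 9
Reactants: 21 5-methoxybenzene-1,3-diol
Product: 22 1-methoxy-3,5-bis(methoxymethoxy)benzene
Conditions: NaH, MOMCl, DMF, 0 °C to rt
Reagents that add atoms: chloromethyl methyl ether COCCl
Why: Williamson O-alkylation of both phenols installs two directing groups for metalation.

Step 10
Reactants: 22 1-methoxy-3,5-bis(methoxymethoxy)benzene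
Product: 24 4-methoxy-2,6-bis(methoxymethoxy)benzaldehyde, via aryllithium 23 (not isolated)
Conditions: n-BuLi, THF, 0 °C; DMF; H2O
Reagents that add atoms: N,N-dimethylformamide CN(C)C=O
Why: Directed ortho metalation; the position between the two OCH2OCH3 groups has two cooperating directors and is the most acidic, and the aryllithium is formylated by DMF.

Step 11
Reactants: 24 4-methoxy-2,6-bis(methoxymethoxy)benzaldehyde
Product: 25 2-(dimethoxymethyl)-5-methoxy-1,3-bis(methoxymethoxy)benzene
Conditions: HC(OMe)3, MeOH, PPTS (cat.), rt; Et3N quench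
Reagents that add atoms: trimethyl orthoformate COC(OC)OC
Why: Acetal formation with the orthoformate as water scavenger masks the aldehyde for the organolithium, hydride and enolate steps that follow; PPTS at rt is too weak to cleave aryl MOM ethers.

Step 12
Reactants: 25 2-(dimethoxymethyl)-5-methoxy-1,3-bis(methoxymethoxy)benzene
Product: 27 3-(dimethoxymethyl)-6-methoxy-2,4-bis(methoxymethoxy)benzaldehyde, via aryllithium 26 (not isolated)
Conditions: n-BuLi, TMEDA, THF, −78 to 0 °C; DMF, −78 °C; H2O
Reagents that add atoms: N,N-dimethylformamide CN(C)C=O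
Why: Second directed ortho metalation; the two remaining ring hydrogens are equivalent, each flanked by OCH2OCH3 and OCH3, so the new formyl group can only enter next to the methoxy group.

Step 13
Reactants: 27 3-(dimethoxymethyl)-6-methoxy-2,4-bis(methoxymethoxy)benzaldehyde
Product: 28 [3-(dimethoxymethyl)-6-methoxy-2,4-bis(methoxymethoxy)phenyl]methanol
Conditions: NaBH4, MeOH, 0 °C
Reagents that add atoms: none
Why: Borohydride reduction of the aldehyde; the acetal and the MOM ethers are stable to NaBH4 in methanol.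

Step 14
Reactants: 28 [3-(dimethoxymethyl)-6-methoxy-2,4-bis(methoxymethoxy)phenyl]methanol
Product: 29 2-(bromomethyl)-4-(dimethoxymethyl)-1-methoxy-3,5-bis(methoxymethoxy)benzene
Conditions: CBr4, PPh3, K2CO3 (solid), CH2Cl2, −20 °C; filtration through basic alumina, used at once
Reagents that add atoms: carbon tetrabromide BrC(Br)(Br)Br
Why: Appel bromination under non-acidic conditions spares the acetal and the MOM ethers; the electron-rich benzylic bromide is carried on without storage.

Step 15
Reactants: 20 (4R)-4-benzyl-3-{[5-(methoxymethoxy)-2,2-dimethyl-2H-chromen-8-yl]acetyl}-1,3-oxazolidin-2-one; 29 2-(bromomethyl)-4-(dimethoxymethyl)-1-methoxy-3,5-bis(methoxymethoxy)benzene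
Product: 31 (4R)-4-benzyl-3-{(2R)-3-[3-(dimethoxymethyl)-6-methoxy-2,4-bis(methoxymethoxy)phenyl]-2-[5-(methoxymethoxy)-2,2-dimethyl-2H-chromen-8-yl]propanoyl}-1,3-oxazolidin-2-one, via sodium enolate 30 (not isolated)
Conditions: NaN(SiMe3)2, THF, −78 °C; then 29, −78 to −40 °C
Reagents that add atoms: none
Why: Evans asymmetric alkylation; the chelated (Z)-sodium enolate is shielded on one face by the benzyl group of the (R)-auxiliary, so the benzylic bromide should add to the opposite face and set the R configuration at the carbon that becomes C3 (aryl outranks the new CH2Ar group, hence the (R)-auxiliary gives 2R here).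

Step 16
Reactants: 31 (4R)-4-benzyl-3-{(2R)-3-[3-(dimethoxymethyl)-6-methoxy-2,4-bis(methoxymethoxy)phenyl]-2-[5-(methoxymethoxy)-2,2-dimethyl-2H-chromen-8-yl]propanoyl}-1,3-oxazolidin-2-one
Product: 32 (2R)-3-[3-(dimethoxymethyl)-6-methoxy-2,4-bis(methoxymethoxy)phenyl]-2-[5-(methoxymethoxy)-2,2-dimethyl-2H-chromen-8-yl]propan-1-ol
Conditions: LiBH4, THF, H2O (1 equiv), 0 °C to rt
Reagents that add atoms: none
Why: Reductive cleavage of the imide by LiBH4 gives the primary alcohol and releases the auxiliary; the stereocentre is not acidic after reduction, and acetal, MOM ethers and chromene are inert to borohydride.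

Step 17
Reactants: 32 (2R)-3-[3-(dimethoxymethyl)-6-methoxy-2,4-bis(methoxymethoxy)phenyl]-2-[5-(methoxymethoxy)-2,2-dimethyl-2H-chromen-8-yl]propan-1-ol
Product: 33 2,6-dihydroxy-3-[(2R)-3-hydroxy-2-(5-hydroxy-2,2-dimethyl-2H-chromen-8-yl)propyl]-4-methoxybenzaldehyde
Conditions: HCl (2 M aq.), MeOH, THF, 40 °C
Reagents that add atoms: water O
Why: Acid-catalysed acetal exchange and hydrolysis should remove the three MOM ethers and the dimethyl acetal in one operation without touching the primary alcohol or the stereocentre.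

Step 18
Reactants: 33 2,6-dihydroxy-3-[(2R)-3-hydroxy-2-(5-hydroxy-2,2-dimethyl-2H-chromen-8-yl)propyl]-4-methoxybenzaldehyde
Product: 34 (3R)-7-hydroxy-3-(5-hydroxy-2,2-dimethyl-2H-chromen-8-yl)-5-methoxy-3,4-dihydro-2H-chromene-8-carbaldehyde
Conditions: PPh3, DIAD, THF (0.01 M), 0 °C to rt
Reagents that add atoms: none
Why: Intramolecular Mitsunobu etherification; only the phenol ortho to the hydroxypropyl chain can reach the activated primary carbon (6-exo-tet), the stereocentre is not involved, and Mitsunobu alkylation of salicylaldehyde-type phenols is well established.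

**Compound list**
1 | 2-bromobenzene-1,3-diol (2-bromoresorcinol) | Oc1cccc(O)c1Br | starting material
2 | (3-bromo-2,4-dihydroxybenzylidene)dimethylammonium chloride | C[N+](C)=Cc1ccc(O)c(Br)c1O.[Cl-] | intermediate
3 | 3-bromo-2,4-dihydroxybenzaldehyde | O=Cc1ccc(O)c(Br)c1O | intermediate
4 | 3-bromo-2-hydroxy-4-(methoxymethoxy)benzaldehyde | COCOc1ccc(C=O)c(O)c1Br | intermediate
5 | 2-bromo-6-ethenyl-3-(methoxymethoxy)phenol | COCOc1ccc(C=C)c(O)c1Br | intermediate
6 | [2-bromo-6-ethenyl-3-(methoxymethoxy)phenoxy]trimethylsilane | COCOc1ccc(C=C)c(O[Si](C)(C)C)c1Br | intermediate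
7 | lithium 6-ethenyl-3-(methoxymethoxy)-2-(trimethylsilyl)phenolate | [Li+].COCOc1ccc(C=C)c([O-])c1[Si](C)(C)C | intermediate
8 | 6-ethenyl-3-(methoxymethoxy)-2-(trimethylsilyl)phenyl trifluoromethanesulfonate | COCOc1ccc(C=C)c(OS(=O)(=O)C(F)(F)F)c1[Si](C)(C)C | intermediate
9 | 3-methylbut-2-enal | CC(C)=CC=O | starting material
10 | 3-ethenyl-6-(methoxymethoxy)benzyne (1,2-didehydro-3-ethenyl-6-(methoxymethoxy)benzene) | COCOC1=CC=C(C=C)C#C1 | intermediate
11 | 6-ethenyl-3-(methoxymethoxy)-2-(2-methylprop-1-en-1-yl)-2H-benzo[b]oxete (racemic, transient) | COCOc1ccc(C=C)c2OC(C=C(C)C)c12 | intermediate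
12 | 2-ethenyl-5-(methoxymethoxy)-6-(3-methylbut-2-en-1-ylidene)cyclohexa-2,4-dien-1-one | COCOC1=CC=C(C=C)C(=O)C1=CC=C(C)C | intermediate
13 | 8-ethenyl-5-(methoxymethoxy)-2,2-dimethyl-2H-chromene | COCOc1ccc(C=C)c2OC(C)(C)C=Cc12 | intermediate
14 | 9-{2-[5-(methoxymethoxy)-2,2-dimethyl-2H-chromen-8-yl]ethyl}-9-borabicyclo[3.3.1]nonane | COCOc1ccc(CCB2C3CCCC2CCC3)c2OC(C)(C)C=Cc12 | intermediate
15 | 2-[5-(methoxymethoxy)-2,2-dimethyl-2H-chromen-8-yl]ethan-1-ol | COCOc1ccc(CCO)c2OC(C)(C)C=Cc12 | intermediate
16 | [5-(methoxymethoxy)-2,2-dimethyl-2H-chromen-8-yl]acetaldehyde | COCOc1ccc(CC=O)c2OC(C)(C)C=Cc12 | intermediate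
17 | [5-(methoxymethoxy)-2,2-dimethyl-2H-chromen-8-yl]acetic acid | COCOc1ccc(CC(=O)O)c2OC(C)(C)C=Cc12 | intermediate
18 | (4R)-4-benzyl-1,3-oxazolidin-2-one | O=C1N[C@H](Cc2ccccc2)CO1 | starting material
19 | [5-(methoxymethoxy)-2,2-dimethyl-2H-chromen-8-yl]acetic pivalic anhydride | COCOc1ccc(CC(=O)OC(=O)C(C)(C)C)c2OC(C)(C)C=Cc12 | intermediate
20 | (4R)-4-benzyl-3-{[5-(methoxymethoxy)-2,2-dimethyl-2H-chromen-8-yl]acetyl}-1,3-oxazolidin-2-one | COCOc1ccc(CC(=O)N3[C@H](Cc4ccccc4)COC3=O)c2OC(C)(C)C=Cc12 | intermediate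
21 | 5-methoxybenzene-1,3-diol (5-methoxyresorcinol) | COc1cc(O)cc(O)c1 | starting material
22 | 1-methoxy-3,5-bis(methoxymethoxy)benzene | COCOc1cc(OC)cc(OCOC)c1 | intermediate
23 | [4-methoxy-2,6-bis(methoxymethoxy)phenyl]lithium | [Li]c1c(OCOC)cc(OC)cc1OCOC | intermediate
24 | 4-methoxy-2,6-bis(methoxymethoxy)benzaldehyde | COCOc1cc(OC)cc(OCOC)c1C=O | intermediate
25 | 2-(dimethoxymethyl)-5-methoxy-1,3-bis(methoxymethoxy)benzene | COCOc1cc(OC)cc(OCOC)c1C(OC)OC | intermediate
26 | [3-(dimethoxymethyl)-6-methoxy-2,4-bis(methoxymethoxy)phenyl]lithium | [Li]c1c(OC)cc(OCOC)c(C(OC)OC)c1OCOC | intermediate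
27 | 3-(dimethoxymethyl)-6-methoxy-2,4-bis(methoxymethoxy)benzaldehyde | O=Cc1c(OC)cc(OCOC)c(C(OC)OC)c1OCOC | intermediate
28 | [3-(dimethoxymethyl)-6-methoxy-2,4-bis(methoxymethoxy)phenyl]methanol | OCc1c(OC)cc(OCOC)c(C(OC)OC)c1OCOC | intermediate
29 | 2-(bromomethyl)-4-(dimethoxymethyl)-1-methoxy-3,5-bis(methoxymethoxy)benzene | BrCc1c(OC)cc(OCOC)c(C(OC)OC)c1OCOC | intermediate
30 | sodium (Z)-enolate of 20 | [Na+].COCOc1ccc(/C=C(\[O-])N3[C@H](Cc4ccccc4)COC3=O)c2OC(C)(C)C=Cc12 | intermediate
31 | (4R)-4-benzyl-3-{(2R)-3-[3-(dimethoxymethyl)-6-methoxy-2,4-bis(methoxymethoxy)phenyl]-2-[5-(methoxymethoxy)-2,2-dimethyl-2H-chromen-8-yl]propanoyl}-1,3-oxazolidin-2-one | O=C([C@H](Cc1c(OC)cc(OCOC)c(C(OC)OC)c1OCOC)c1ccc(OCOC)c2c1OC(C)(C)C=C2)N1[C@H](Cc2ccccc2)COC1=O | intermediate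
32 | (2R)-3-[3-(dimethoxymethyl)-6-methoxy-2,4-bis(methoxymethoxy)phenyl]-2-[5-(methoxymethoxy)-2,2-dimethyl-2H-chromen-8-yl]propan-1-ol | OC[C@H](Cc1c(OC)cc(OCOC)c(C(OC)OC)c1OCOC)c1ccc(OCOC)c2c1OC(C)(C)C=C2 | intermediate
33 | 2,6-dihydroxy-3-[(2R)-3-hydroxy-2-(5-hydroxy-2,2-dimethyl-2H-chromen-8-yl)propyl]-4-methoxybenzaldehyde | OC[C@H](Cc1c(OC)cc(O)c(C=O)c1O)c1ccc(O)c2c1OC(C)(C)C=C2 | intermediate
34 | (3R)-7-hydroxy-3-(5-hydroxy-2,2-dimethyl-2H-chromen-8-yl)-5-methoxy-3,4-dihydro-2H-chromene-8-carbaldehyde | COc1cc(O)c(C=O)c2c1C[C@H](c1ccc(O)c3c1OC(C)(C)C=C3)CO2 | target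

**Step count and risks**
Total step count: 18. Longest linear sequence: 12 steps (steps 1 to 8, then 15 to 18, from 2-bromoresorcinol); the ring A branch (steps 9 to 14) joins at step 15.

Steps most likely to fail:

1. Step 5 (key step). Possible failure: oxygen attack at the wrong aryne carbon, ene reaction of the aryne with the allylic C–H bonds of 9, or trapping of the aryne by vinyl groups of 8 and 13. Fallback: the chromene is made by organolithium chemistry from bromophenol 5. Treatment of 5 with n-BuLi (2.2 equiv, THF, −78 °C; phenol deprotonation, then bromine–lithium exchange) and addition of the dianion to aldehyde 9 should give 2-(1-hydroxy-3-methylbut-2-en-1-yl)-3-(methoxymethoxy)-6-ethenylphenol F1. Warming F1 with catalytic PPTS in toluene (loss of water to ortho-quinone methide 12, then oxa-6π closure) returns to chromene 13.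

2. Step 14. Possible failure: ionization and oligomerization of the electron-rich benzylic bromide during its preparation and before it meets the enolate. Fallback: steps 8 and 13 to 16 are replaced by a condensation and hydrogenation sequence from acid 17 and aldehyde 27. Perkin condensation (Ac2O, Et3N, 100 °C) should give (2E)-3-[3-(dimethoxymethyl)-6-methoxy-2,4-bis(methoxymethoxy)phenyl]-2-[5-(methoxymethoxy)-2,2-dimethyl-2H-chromen-8-yl]prop-2-enoic acid F2. Carboxylate-directed asymmetric hydrogenation with [Ir(cod)(SIPHOX)]BArF (H2, Et3N, MeOH; ligand enantiomer chosen for the R acid) should give (2R)-3-[3-(dimethoxymethyl)-6-methoxy-2,4-bis(methoxymethoxy)phenyl]-2-[5-(methoxymethoxy)-2,2-dimethyl-2H-chromen-8-yl]propanoic acid F3, with the undirected chromene alkene expected to react more slowly. Reduction of F3 with LiAlH4 (THF, 0 °C) returns to alcohol 32.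

3. Step 18. Possible failure: intermolecular O-alkylation of the two spectator phenols and addition of the phosphine–azodicarboxylate betaine to the aldehyde, in competition with ring closure. Fallback: the chroman ring is closed by Williamson etherification from alcohol 32. MsCl and Et3N (CH2Cl2, 0 °C) should give (2R)-3-[3-(dimethoxymethyl)-6-methoxy-2,4-bis(methoxymethoxy)phenyl]-2-[5-(methoxymethoxy)-2,2-dimethyl-2H-chromen-8-yl]propyl methanesulfonate F4. Deprotection (HCl, MeOH, THF, 40 °C) should give (2R)-3-(3-formyl-2,4-dihydroxy-6-methoxyphenyl)-2-(5-hydroxy-2,2-dimethyl-2H-chromen-8-yl)propyl methanesulfonate F5. K2CO3 in dilute DMF at 40 °C (6-exo-tet displacement by the ortho phenoxide) then gives target 34.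

Further compounds
F1 | step 5 | 2-(1-hydroxy-3-methylbut-2-en-1-yl)-3-(methoxymethoxy)-6-ethenylphenol | COCOc1ccc(C=C)c(O)c1C(O)C=C(C)C
F2 | step 14 | (2E)-3-[3-(dimethoxymethyl)-6-methoxy-2,4-bis(methoxymethoxy)phenyl]-2-[5-(methoxymethoxy)-2,2-dimethyl-2H-chromen-8-yl]prop-2-enoic acid | OC(=O)/C(=C/c1c(OC)cc(OCOC)c(C(OC)OC)c1OCOC)c1ccc(OCOC)c2c1OC(C)(C)C=C2
F3 | step 14 | (2R)-3-[3-(dimethoxymethyl)-6-methoxy-2,4-bis(methoxymethoxy)phenyl]-2-[5-(methoxymethoxy)-2,2-dimethyl-2H-chromen-8-yl]propanoic acid | OC(=O)[C@H](Cc1c(OC)cc(OCOC)c(C(OC)OC)c1OCOC)c1ccc(OCOC)c2c1OC(C)(C)C=C2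
F4 | step 18 | (2R)-3-[3-(dimethoxymethyl)-6-methoxy-2,4-bis(methoxymethoxy)phenyl]-2-[5-(methoxymethoxy)-2,2-dimethyl-2H-chromen-8-yl]propyl methanesulfonate | CS(=O)(=O)OC[C@H](Cc1c(OC)cc(OCOC)c(C(OC)OC)c1OCOC)c1ccc(OCOC)c2c1OC(C)(C)C=C2
F5 | step 18 | (2R)-3-(3-formyl-2,4-dihydroxy-6-methoxyphenyl)-2-(5-hydroxy-2,2-dimethyl-2H-chromen-8-yl)propyl methanesulfonate | CS(=O)(=O)OC[C@H](Cc1c(OC)cc(O)c(C=O)c1O)c1ccc(O)c2c1OC(C)(C)C=C2
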